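**Abbreviations and numbering.** TBS = tert-butyldimethylsilyl, TES = triethylsilyl, TMS = trimethylsilyl. The decalin is numbered as a naphthalene: ring B = C1–C4, C4a, C8a; ring A = C4a, C5–C8, C8a. C1 carries the acid chain (C1″ = CO2H to C7″, bonded to C1), C2 the ylidene (C1′, ketone C2′, carbinol C3′). α is the face of the two ring-fusion hydrogens, β the opposite face. Compound numbers 1–33 are fixed as in the list after the steps.

## Analysis of the target

The target is a cis-fused 1,2,4a,5,6,7,8,8a-octahydronaphthalene with methyls on C3, C6 and C8, a hydroxyl on C7, an exocyclic ylidene on C2 and a trienoic acid on C1. It has six stereocentres, (1R,4aS,6S,7R,8R,8aR). The fusion hydrogens are cis (α), the C6 and C8 methyls are α and the C7 hydroxyl is β, so the three ring A substituents alternate and are all equatorial on a chair. The C8 methyl is trans to the C8a–C1 bond, and the C1 chain is α, pseudoaxial and anti to the C8a–C8 bond. Ring B holds a linear dienone C4=C3–C2=C1′–C2′=O with an (E) ylidene (acyl group turned toward C1, away from the C3 methyl) and a free primary α-hydroxyl. C1 bears a (2E,4Z,6E)-4,6-dimethylhepta-2,4,6-trienoic acid whose central trisubstituted alkene is Z. Sensitive points are the C1–H (doubly allylic and γ to the ketone), the Z alkene and polyene acid, and the α-hydroxy enone. The difficulty is five contiguous ring stereocentres with a cis fusion, plus two different unsaturated arms on neighbouring C1 and C2 that need carbonyl chemistry at C2 which the finished arms would not survive. The strategy rests on ring B: an oxygen-level C2 beside the methyl-bearing C3, the C3=C4 alkene (one oxidation away from a C2=C3 enol ether) and the cis C4a/C8a fusion are together the retron of a 2-silyloxy-3-methylbuta-1,3-diene added across C4a=C8a of a ring A cyclohex-2-enone.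

## Retrosynthetic reasoning

**Ylidene hydroxy ketone.** After removal of the two silyl ethers (33 ⇒ 32), the C2=C1′–C2′=O unit is traced to the tertiary propargylic alcohol 31 by a Meyer–Schuster transform. This keeps the base-sensitive dienone and the acidified C1–H out of the route until the last but one step. The forward reaction must give a 1,3-oxygen shift and the (E) ylidene. Cutting C2–C1′ then gives ketone 21 and alkyne 22.

**Triene acid.** The chain is cut at C3″–C4″ (sp2–sp2 coupling of iodide 28 with boronate 29), at C4″=C5″ (Z-selective α-iodo ylide olefination of enal 27) and at C6″=C7″ (E-selective stabilized-ylide olefination of aldehyde 26). Each cut fixes one alkene geometry by a reaction known to deliver it. The cuts are made while C2 is a protected carbinol (25–30), so no enolizable carbonyl flanks the C1 aldehyde.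

**C1–C7″ bond.** The one-carbon arm on C1 of 20 is cut back to enone 18. Forward, the kinetic α′-enolate must take a one-carbon electrophile on the α face, anti to the pseudoaxial C8a–C8 bond. This sets C1.

**Ring B oxidation pattern.** Enone 18 is the dehydrogenation product of the regiodefined C2=C3 silyl enol ether 17. 17 is adduct 14 without its C5 oxygen; the carbonyl is removed by reduction, thioacylation and radical deoxygenation.

**Key disconnection.** The C1–C8a and C4–C4a bonds of 14 are cut in a retro-[4+2] to enone 11 and diene 13. This is chosen because it builds ring B, both fusion stereocentres and the correctly placed enol ether from two simple components. The forward step needs "para" regiochemistry and approach anti to the C8 methyl.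

**Enone 11.** The C4a=C8a alkene is cut by ring-closing metathesis to dienone 10, and the C4a–C5 bond by vinyl addition to aldehyde 8. The C7–C8 bond is cut by crotylation of aldehyde 3 with stannane 4. The ring needs C6-Me, C7-O and C8-Me all trans, which is the all-syn triad in the open chain. An anti-selective crotylation would not map onto it, so the forward reaction must be syn-selective and Felkin-controlled. C6 comes from hydroxy ester 1. Diene 13 is the silyl enol ether of enone 12.

## Alternatives that were turned down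

**Alternative 1:** Ring A is disconnected at C6–C7. Forward, single-electron reduction of aldehyde A1 (ring B cyclohexene ketal with a 1-oxopropan-2-yl arm on C8a and an allyl group on C4a) gives a ketyl that adds 6-exo to the allyl alkene and yields carbinol A2.
- For: it forms ring A with the C7 hydroxyl at the right oxidation level and carries no surplus oxygen. On this point it is stronger than the chosen route, which spends three steps removing the C5 carbonyl.
- Against: a ketyl must add to an unactivated terminal alkene, where simple reduction and pinacol coupling compete. C6 and C7 arise together from one radical step with little to bias the C6 methyl. A1 needs three stereocentres (C4a, C8a and the epimerizable C8 beside the aldehyde) built on a flexible monocycle. A2 still lacks all C1 and C2 functionality.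
- Comparison: the chosen strategy sets the fusion in the ring-forming event from a rigid enone reached by standard acyclic stereocontrol.

**Alternative 2:** Ring B is disconnected at C1–C8a. Forward, a mild carbonate base makes the β-keto ester carbon of enone A3 (ring A 2-methylcyclohexenone with a (Z)-enone keto ester arm on C4a) add to C8a, giving the enolized keto ester A4.
- For: the tether enforces the cis fusion with no facial question at C8a, and C1 arrives with a carbon substituent. On both points it is as strong as or stronger than the cycloaddition.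
- Against: A3 needs a (Z)-enone arm prone to isomerization and polymerization. In A4, C1 and C2 are a fully enolized keto ester; the ketone cannot be alkynylated beside the acidic ester, so the chain and ylidene need several redox detours and C1 must be set again. The C7 ketone must be reduced selectively between two methyl-bearing carbons.
- Comparison: no step saving overall; the chosen route offers a two-component assembly and a regiodefined enol ether that leads directly to the C3=C4 enone.

**Alternative 3:** Ring B is disconnected at C1–C2. Forward, a Lewis acid makes the γ-carbon of the silyl dienol ether arm of A5 (ring A cyclohexane with a (Z)-enynone arm on C4a and the dienol ether arm on C8a) attack the ynone β-carbon (6-exo-dig), giving A6 with the ylidene ketone and the C1 enal in place.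
- For: the endgame is clearly shorter than the chosen one. There is no C5 deoxygenation, no C1 functionalization and no Meyer–Schuster step.
- Against: all five ring A stereocentres, including the cis C4a/C8a pair, must be built beforehand on a cyclohexane carrying two sensitive arms, which moves the whole stereochemical problem into the precursor. The ylidene geometry and the C1 configuration are left to allenoate protonation and thermodynamics. The Lewis acid may desilylate or isomerize the arms.
- Comparison: the chosen strategy places its risk in one well-understood cycloaddition on simple compounds, at the cost of a longer endgame.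

Key step: step 11

Remark: the carbinol carbons C5 (in 15, 16) and C2 (in 24–31) are cleared later, so their configuration is left open and either epimer is carried on.

## Steps

Step 1
Reactants: 1 methyl (S)-3-hydroxy-2-methylpropanoate
Product: 2 methyl (S)-3-[(tert-butyldimethylsilyl)oxy]-2-methylpropanoate
Conditions: TBSCl, imidazole, DMF, 0 °C → rt
Reagents that add atoms: tert-butyldimethylsilyl chloride, CC(C)(C)[Si](C)(C)Cl
Why: Silylation of a primary alcohol; the stereocentre (the future C6) is not touched.

Step 2
Reactants: 2 methyl (S)-3-[(tert-butyldimethylsilyl)oxy]-2-methylpropanoate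
Product: 3 (S)-3-[(tert-butyldimethylsilyl)oxy]-2-methylpropanal
Conditions: iBu2AlH (1.05 equiv), CH2Cl2, −78 °C; aq. potassium sodium tartrate
Reagents that add atoms: none
Why: Partial ester reduction; the tetrahedral aluminium hemiacetal is stable at −78 °C and should release the aldehyde only on work-up, and the crude aldehyde is used at once to avoid α-epimerization.

Step 3
Reactants: 3 (S)-3-[(tert-butyldimethylsilyl)oxy]-2-methylpropanal; 4 (E)-but-2-en-1-yl(tributyl)stannane
Product: 5 (2S,3S,4R)-1-[(tert-butyldimethylsilyl)oxy]-2,4-dimethylhex-5-en-3-ol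
Conditions: BF3·OEt2, CH2Cl2, −78 °C
Reagents that add atoms: none
Why: Lewis-acid-promoted crotylstannane addition through an open transition state should give the C7/C8 syn relationship from either crotyl geometry. Felkin–Anh attack anti to the CH2OTBS group (BF3 does not chelate) should give C6/C7 syn, so both preferences are matched for the all-syn triad.

Step 4
Reactants: 5 (2S,3S,4R)-1-[(tert-butyldimethylsilyl)oxy]-2,4-dimethylhex-5-en-3-ol
Product: 6 (2S,3S,4R)-1,3-bis[(tert-butyldimethylsilyl)oxy]-2,4-dimethylhex-5-ene
Conditions: TBSOTf, 2,6-lutidine, CH2Cl2, −78 → 0 °C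
Reagents that add atoms: tert-butyldimethylsilyl trifluoromethanesulfonate, CC(C)(C)[Si](C)(C)OS(=O)(=O)C(F)(F)F
Why: Silylation of a hindered secondary alcohol with the silyl triflate.

Step 5
Reactants: 6 (2S,3S,4R)-1,3-bis[(tert-butyldimethylsilyl)oxy]-2,4-dimethylhex-5-ene
Product: 7 (2S,3S,4R)-3-[(tert-butyldimethylsilyl)oxy]-2,4-dimethylhex-5-en-1-ol
Conditions: HF·pyridine, pyridine, THF, 0 °C → rt
Reagents that add atoms: none
Why: Selective desilylation; the primary TBS ether should be cleaved much faster than the secondary one flanked by two branched carbons.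

Step 6
Reactants: 7 (2S,3S,4R)-3-[(tert-butyldimethylsilyl)oxy]-2,4-dimethylhex-5-en-1-ol
Product: 8 (2R,3S,4R)-3-[(tert-butyldimethylsilyl)oxy]-2,4-dimethylhex-5-enal
Conditions: Dess–Martin periodinane, CH2Cl2, 0 °C → rt
Reagents that add atoms: none
Why: Dess–Martin oxidation under non-basic conditions should leave the α-stereocentre (C6) intact; the descriptor changes only through priorities.

Step 7
Reactants: 8 (2R,3S,4R)-3-[(tert-butyldimethylsilyl)oxy]-2,4-dimethylhex-5-enal
Product: 9 (4S,5S,6R)-5-[(tert-butyldimethylsilyl)oxy]-4,6-dimethylocta-1,7-dien-3-ol (C3 epimers)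
Conditions: CH2=CHMgBr, THF, −78 °C
Reagents that add atoms: vinylmagnesium bromide, C=C[Mg]Br
Why: Grignard 1,2-addition; the new carbinol centre is oxidized in the next step, so its configuration does not matter.

Step 8
Reactants: 9 (4S,5S,6R)-5-[(tert-butyldimethylsilyl)oxy]-4,6-dimethylocta-1,7-dien-3-ol
Product: 10 (4R,5S,6R)-5-[(tert-butyldimethylsilyl)oxy]-4,6-dimethylocta-1,7-dien-3-one
Conditions: Dess–Martin periodinane, CH2Cl2, 0 °C
Reagents that add atoms: none
Why: Dess–Martin oxidation of the allylic alcohol to the vinyl ketone without base, so C6 should not epimerize; the dienone is used directly.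

Step 9
Reactants: 10 (4R,5S,6R)-5-[(tert-butyldimethylsilyl)oxy]-4,6-dimethylocta-1,7-dien-3-one
Product: 11 (4R,5S,6R)-5-[(tert-butyldimethylsilyl)oxy]-4,6-dimethylcyclohex-2-en-1-one (ring A enone)
Conditions: second-generation Grubbs catalyst (H2IMes)(PCy3)Cl2Ru=CHPh (3 mol%), CH2Cl2, 40 °C
Reagents that add atoms: none
Why: Ring-closing metathesis of a vinyl ketone with a terminal alkene should close the six-membered enone (C4a=C8a) with loss of ethene; no stereocentre is involved.

Step 10
Reactants: 12 3-methylbut-3-en-2-one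
Product: 13 tert-butyldimethyl[(3-methylbuta-1,3-dien-2-yl)oxy]silane
Conditions: TBSOTf, Et3N, Et2O, 0 °C
Reagents that add atoms: tert-butyldimethylsilyl trifluoromethanesulfonate, CC(C)(C)[Si](C)(C)OS(=O)(=O)C(F)(F)F
Why: Soft enolization and O-silylation; the acetyl methyl is the only enolizable position, so a single 2-silyloxydiene should form.

Step 11
Reactants: 11 (4R,5S,6R)-5-[(tert-butyldimethylsilyl)oxy]-4,6-dimethylcyclohex-2-en-1-one; 13 tert-butyldimethyl[(3-methylbuta-1,3-dien-2-yl)oxy]silane
Product: 14 cis-fused adduct (C2=C3 TBS enol ether, C5 ketone, 3-methyl, 6α- and 8α-methyl, 7β-OTBS, 4aα-H, 8aα-H)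
Conditions: Et2AlCl (1.1 equiv), 13 (3 equiv), CH2Cl2, −78 → −30 °C; Et3N, then aq. NaHCO3
Reagents that add atoms: none
Why: Et2AlCl binds the C5 carbonyl and lowers the enone LUMO; the diene HOMO is largest at the CH2 next to the silyloxy carbon, so that terminus bonds to the β-carbon C8a and the other terminus to C4a in a concerted, asynchronous [4+2] cycloaddition with the C1–C8a bond leading. The closest known reaction type is the Lewis-acid-promoted Diels–Alder reaction of 2-silyloxybuta-1,3-dienes with 4-substituted cyclohex-2-enones. Ring B closes by cycloaddition, suprafacial on both partners, forming C1–C8a and C4–C4a on one face of the ring A alkene. The cis relationship of C4a and C8a follows from suprafacial addition to the ring-locked cis alkene. Their relationship to the C6–C8 triad is set by the face of approach, which should be anti to the C8 methyl on the carbon next to the reacting C8a, as 4-substituted cyclohexenones react anti to the 4-substituent. The regioselectivity needed ("para", oxygen at C2) is secured by the 2-silyloxy donor, which outweighs the 3-methyl group; the diene has no terminal substituents, so no endo/exo question arises. The silyl enol ether must survive and C4a must not epimerize, which the low temperature, the robust TBS group and the amine/bicarbonate quench should secure. The bulky, non-chelating C7 silyl ether should stay equatorial and not tie the Lewis acid to the β face.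

Step 12
Reactants: 14 cis-fused adduct (C2=C3 TBS enol ether, C5 ketone)
Product: 15 C5 alcohol (C5 epimers; C2=C3 TBS enol ether, 7β-OTBS, cis-fused)
Conditions: LiAlH4, Et2O, −78 → −20 °C
Reagents that add atoms: none
Why: Hydride reduction of the ketone under aprotic, cold conditions should be faster than enolization toward C4a, so the cis fusion is kept; the silyl enol ether is inert to hydride.

Step 13
Reactants: 15 C5 alcohol
Product: 16 O-(C5) 1H-imidazole-1-carbothioate of 15
Conditions: Im2C=S, DMAP, toluene, 80 °C
Reagents that add atoms: 1,1′-thiocarbonyldiimidazole, S=C(n1ccnc1)n1ccnc1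
Why: Thioacylation of a hindered secondary alcohol with thiocarbonyldiimidazole under neutral conditions, which the silyl enol ether tolerates.

Step 14
Reactants: 16 O-(C5) 1H-imidazole-1-carbothioate
Product: 17 C5-deoxy silyl enol ether (C2=C3 TBS enol ether, 7β-OTBS, 6α,8α-dimethyl, cis-fused)
Conditions: Bu3SnH, AIBN, toluene, 100 °C
Reagents that add atoms: none
Why: Barton–McCombie deoxygenation; the secondary C5 radical has no fragmentation or cyclization path and should be reduced to CH2 without touching a stereocentre.

Step 15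
Reactants: 17 C5-deoxy silyl enol ether
Product: 18 enone (C2 ketone, C3=C4, 3-methyl, 7β-OTBS, 6α,8α-dimethyl, 4aα-H, 8aα-H)
Conditions: Pd(OAc)2 (1.1 equiv), MeCN, rt
Reagents that add atoms: none
Why: Saegusa–Ito oxidation; divalent palladium forms the C3 palladium enolate of the regiodefined enol ether, and syn β-hydride elimination toward the ring CH2 (C4) should give the conjugated endocyclic enone, as 2-methylcyclohexanone silyl enol ethers do.

Step 16
Reactants: 18 enone (C2 ketone, C3=C4)
Product: 20 1α-(hydroxymethyl) enone (C2 ketone; C3=C4; 7β-OTBS), via lithium dienolate 19 (not isolated)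
Conditions: LiN(iPr)2, THF, −78 °C; CH2O (gas), −78 °C; aq. NH4Cl
Reagents that add atoms: formaldehyde, C=O
Why: Kinetic α′-deprotonation of a cyclohexenone gives the cross-conjugated enolate at C1, and aldol addition to monomeric formaldehyde forms the C1–C7″ bond. The electrophile should enter on the α face, anti to the pseudoaxial C8a–C8 bond, which sets C1.

Step 17
Reactants: 20 1α-(hydroxymethyl) enone
Product: 21 1α-[(triethylsilyloxy)methyl] enone (C2 ketone, C3=C4, 7β-OTBS)
Conditions: Et3SiCl, imidazole, CH2Cl2, 0 °C
Reagents that add atoms: chlorotriethylsilane, CC[Si](Cl)(CC)CC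
Why: Silylation of the primary alcohol; it removes the retro-aldol and dehydration paths of the β-hydroxy ketone before the basic next step.

Step 18
Reactants: 21 1α-[(triethylsilyloxy)methyl] enone; 22 tert-butyldimethyl(prop-2-yn-1-yloxy)silane
Product: 25 C2 alkynyl carbinol trimethylsilyl ether (1α-CH2OTES; C2 bearing OTMS and the 3-(TBS-oxy)prop-1-ynyl group; C3=C4), via lithium acetylide 23 (not isolated), via lithium alkoxide 24 (not isolated)
Conditions: 22, n-BuLi, THF, −78 °C; 21, −78 → −30 °C; Me3SiCl, → rt
Reagents that add atoms: chlorotrimethylsilane, C[Si](C)(C)Cl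
Why: 1,2-Addition of a lithium acetylide to the enone carbonyl (acetylides do not add in a conjugate sense), then O-silylation of the tertiary alkoxide in the flask. The C2 configuration is immaterial, and the silyl ether blocks retro-aldol and β-elimination once C7″ becomes an aldehyde.

Step 19
Reactants: 25 C2 alkynyl carbinol trimethylsilyl ether (1α-CH2OTES)
Product: 26 C1 aldehyde (1α-formyl, C2 OTMS and alkynyl, C3=C4, 7β-OTBS)
Conditions: (COCl)2, DMSO, CH2Cl2, −78 → −40 °C; Et3N, → 0 °C
Reagents that add atoms: none
Why: Swern oxidation applied directly to a primary triethylsilyl ether; chlorodimethylsulfonium chloride cleaves the unhindered primary TES ether to the alkoxysulfonium salt, which Et3N collapses to the aldehyde. The hindered tertiary TMS ether and the TBS ethers should be left.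

Step 20
Reactants: 26 C1 aldehyde
Product: 27 (E)-2-methyl enal on C1 (C7″H=C6″(CH3)–CHO; C2 OTMS and alkynyl)
Conditions: Ph3P=C(CH3)CHO, toluene, 90 °C
Reagents that add atoms: 2-(triphenylphosphoranylidene)propanal, CC(C=O)=P(c1ccccc1)(c1ccccc1)c1ccccc1
Why: Wittig reaction with a stabilized, weakly basic ylide should give the (E)-trisubstituted enal (C6″=C7″) and leave the α-stereocentre C1 of the β-silyloxy aldehyde alone.

Step 21
Reactants: 27 (E)-2-methyl enal
Product: 28 (1E,3Z)-4-iodo-2-methylpenta-1,3-dienyl compound (C4″ iodide; C2 OTMS and alkynyl)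
Conditions: [Ph3PCH(I)CH3]I, NaN(SiMe3)2, THF, −78 °C; then 27, −78 → −20 °C
Reagents that add atoms: (1-iodoethyl)triphenylphosphonium iodide, CC(I)[P+](c1ccccc1)(c1ccccc1)c1ccccc1.[I-]
Why: Stork–Zhao-type olefination with the α-iodo ylide should give the (Z)-2-iodoalkene kinetically (iodine cis to C6″), which is the geometry needed for the Z C4″=C5″ bond after coupling with retention.

Step 22
Reactants: 28 (1E,3Z)-dienyl iodide; 29 ethyl (E)-3-(4,4,5,5-tetramethyl-1,3,2-dioxaborolan-2-yl)prop-2-enoate
Product: 30 ethyl (2E,4Z,6E)-trienoate (C2 OTMS and alkynyl, 7β-OTBS)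
Conditions: PdCl2(dppf) (5 mol%), K3PO4, THF/H2O, 40 °C
Reagents that add atoms: none
Why: Suzuki–Miyaura coupling of an alkenyl iodide with an alkenyl boronate proceeds with retention at both partners, so the C3″–C4″ bond should form with the 4Z and 2E geometries intact.

Step 23
Reactants: 30 ethyl (2E,4Z,6E)-trienoate
Product: 31 trienoic acid with free tertiary C2 carbinol (C2 OH and 3-(TBS-oxy)prop-1-ynyl, 7β-OTBS)
Conditions: LiOH, THF/MeOH/H2O, rt; 0.5 M HCl to pH 4, 0 °C
Reagents that add atoms: lithium hydroxide, [Li+].[OH-]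
Why: Saponification of the ester; hydroxide and the mildly acidic work-up should also cleave the trimethylsilyl ether, while the TBS ethers stay. C1 is only allylic at this stage and is not at risk from base.

Step 24
Reactants: 31 trienoic acid with free tertiary C2 carbinol
Product: 32 (E)-ylidene ketone (C2=C1′–C2′(=O)–C3′H2OTBS, 7β-OTBS, free acid)
Conditions: Ph3PAuNTf2 (5 mol%), MeOH (2 equiv), toluene, rt
Reagents that add atoms: water, O (the C2 hydroxyl leaves as water and the carbonyl oxygen is returned from the medium; net isomerization)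
Why: Gold-catalysed Meyer–Schuster rearrangement of a tertiary propargylic alcohol gives the enone by a formal 1,3-oxygen shift. The (E) ylidene should prevail, because the acyl group avoids the C3 methyl and lies toward C1, whose chain is then pseudoaxial as in the target.

Step 25
Reactants: 32 (E)-ylidene ketone bis-TBS ether
Product: 33 (2E,4Z,6E)-7-[(1R,2E,4aS,6S,7R,8R,8aR)-7-hydroxy-2-(3-hydroxy-2-oxopropylidene)-3,6,8-trimethyl-1,2,4a,5,6,7,8,8a-octahydronaphthalen-1-yl]-4,6-dimethylhepta-2,4,6-trienoic acid
Conditions: HF·pyridine, pyridine, THF, 0 °C → rt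
Reagents that add atoms: none
Why: Buffered fluoride desilylation should remove the primary and the hindered secondary TBS ether without base, so the C1–H and the Z alkene are not exposed to isomerizing conditions.

## Compound list

1 | methyl (S)-3-hydroxy-2-methylpropanoate | COC(=O)[C@@H](C)CO | starting material
2 | methyl (S)-3-[(tert-butyldimethylsilyl)oxy]-2-methylpropanoate | COC(=O)[C@@H](C)CO[Si](C)(C)C(C)(C)C | intermediate
3 | (S)-3-[(tert-butyldimethylsilyl)oxy]-2-methylpropanal | O=C[C@@H](C)CO[Si](C)(C)C(C)(C)C | intermediate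
4 | (E)-but-2-en-1-yl(tributyl)stannane | C/C=C/C[Sn](CCCC)(CCCC)CCCC | starting material
5 | (2S,3S,4R)-1-[(tert-butyldimethylsilyl)oxy]-2,4-dimethylhex-5-en-3-ol | CC(C)(C)[Si](C)(C)OC[C@H](C)[C@@H](O)[C@H](C)C=C | intermediate
6 | (2S,3S,4R)-1,3-bis[(tert-butyldimethylsilyl)oxy]-2,4-dimethylhex-5-ene | CC(C)(C)[Si](C)(C)OC[C@H](C)[C@@H](O[Si](C)(C)C(C)(C)C)[C@H](C)C=C | intermediate
7 | (2S,3S,4R)-3-[(tert-butyldimethylsilyl)oxy]-2,4-dimethylhex-5-en-1-ol | OC[C@H](C)[C@@H](O[Si](C)(C)C(C)(C)C)[C@H](C)C=C | intermediate
8 | (2R,3S,4R)-3-[(tert-butyldimethylsilyl)oxy]-2,4-dimethylhex-5-enal | O=C[C@H](C)[C@@H](O[Si](C)(C)C(C)(C)C)[C@H](C)C=C | intermediate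
9 | (4S,5S,6R)-5-[(tert-butyldimethylsilyl)oxy]-4,6-dimethylocta-1,7-dien-3-ol (C3 epimers) | C=CC(O)[C@H](C)[C@@H](O[Si](C)(C)C(C)(C)C)[C@H](C)C=C | intermediate
10 | (4R,5S,6R)-5-[(tert-butyldimethylsilyl)oxy]-4,6-dimethylocta-1,7-dien-3-one | C=CC(=O)[C@H](C)[C@@H](O[Si](C)(C)C(C)(C)C)[C@H](C)C=C | intermediate
11 | (4R,5S,6R)-5-[(tert-butyldimethylsilyl)oxy]-4,6-dimethylcyclohex-2-en-1-one | O=C1C=C[C@@H](C)[C@H](O[Si](C)(C)C(C)(C)C)[C@H]1C | intermediate
12 | 3-methylbut-3-en-2-one | CC(=O)C(C)=C | starting material
13 | tert-butyldimethyl[(3-methylbuta-1,3-dien-2-yl)oxy]silane | C=C(C)C(=C)O[Si](C)(C)C(C)(C)C | intermediate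
14 | cis-fused adduct: C2=C3 TBS enol ether, C5 ketone, 3-methyl, 6α,8α-dimethyl, 7β-OTBS, 4aα-H, 8aα-H | CC1=C(O[Si](C)(C)C(C)(C)C)C[C@@H]2[C@@H](C)[C@H](O[Si](C)(C)C(C)(C)C)[C@@H](C)C(=O)[C@@H]2C1 | intermediate
15 | C5 alcohol of 14 (C5 epimers) | CC1=C(O[Si](C)(C)C(C)(C)C)C[C@@H]2[C@@H](C)[C@H](O[Si](C)(C)C(C)(C)C)[C@@H](C)C(O)[C@@H]2C1 | intermediate
16 | O-(C5) 1H-imidazole-1-carbothioate of 15 | CC1=C(O[Si](C)(C)C(C)(C)C)C[C@@H]2[C@@H](C)[C@H](O[Si](C)(C)C(C)(C)C)[C@@H](C)C(OC(=S)n3ccnc3)[C@@H]2C1 | intermediate
17 | C5-deoxy compound: C2=C3 TBS enol ether, 3-methyl, 6α,8α-dimethyl, 7β-OTBS, cis-fused | CC1=C(O[Si](C)(C)C(C)(C)C)C[C@@H]2[C@@H](C)[C@H](O[Si](C)(C)C(C)(C)C)[C@@H](C)C[C@@H]2C1 | intermediate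
18 | enone: C2 ketone, C3=C4, 3-methyl, 6α,8α-dimethyl, 7β-OTBS, 4aα-H, 8aα-H | CC1=C[C@H]2C[C@H](C)[C@@H](O[Si](C)(C)C(C)(C)C)[C@H](C)[C@H]2CC1=O | intermediate
19 | lithium dienolate of 18 (C1=C2–O−, C3=C4) | CC1=C[C@H]2C[C@H](C)[C@@H](O[Si](C)(C)C(C)(C)C)[C@H](C)[C@H]2C=C1[O-].[Li+] | intermediate (not isolated)
20 | 1α-(hydroxymethyl) derivative of 18 | CC1=C[C@H]2C[C@H](C)[C@@H](O[Si](C)(C)C(C)(C)C)[C@H](C)[C@H]2[C@H](CO)C1=O | intermediate
21 | 1α-[(triethylsilyloxy)methyl] derivative of 18 | CC1=C[C@H]2C[C@H](C)[C@@H](O[Si](C)(C)C(C)(C)C)[C@H](C)[C@H]2[C@H](CO[Si](CC)(CC)CC)C1=O | intermediate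
22 | tert-butyldimethyl(prop-2-yn-1-yloxy)silane | C#CCO[Si](C)(C)C(C)(C)C | starting material
23 | lithium acetylide of 22 | [Li+].[C-]#CCO[Si](C)(C)C(C)(C)C | intermediate (not isolated)
24 | lithium alkoxide: C2 O−, C2 3-(TBS-oxy)prop-1-ynyl, 1α-CH2OTES | CC1=C[C@H]2C[C@H](C)[C@@H](O[Si](C)(C)C(C)(C)C)[C@H](C)[C@H]2[C@H](CO[Si](CC)(CC)CC)C1([O-])C#CCO[Si](C)(C)C(C)(C)C.[Li+] | intermediate (not isolated)
25 | C2 carbinol TMS ether: C2 OTMS and 3-(TBS-oxy)prop-1-ynyl, 1α-CH2OTES, C3=C4, 7β-OTBS | CC1=C[C@H]2C[C@H](C)[C@@H](O[Si](C)(C)C(C)(C)C)[C@H](C)[C@H]2[C@H](CO[Si](CC)(CC)CC)C1(O[Si](C)(C)C)C#CCO[Si](C)(C)C(C)(C)C | intermediate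
26 | 1α-formyl compound (C2 OTMS and alkynyl) | CC1=C[C@H]2C[C@H](C)[C@@H](O[Si](C)(C)C(C)(C)C)[C@H](C)[C@H]2[C@H](C=O)C1(O[Si](C)(C)C)C#CCO[Si](C)(C)C(C)(C)C | intermediate
27 | 1α-[(E)-2-methyl-3-oxoprop-1-enyl] compound | CC1=C[C@H]2C[C@H](C)[C@@H](O[Si](C)(C)C(C)(C)C)[C@H](C)[C@H]2[C@H](/C=C(C)/C=O)C1(O[Si](C)(C)C)C#CCO[Si](C)(C)C(C)(C)C | intermediate
28 | 1α-[(1E,3Z)-4-iodo-2-methylpenta-1,3-dienyl] compound | CC1=C[C@H]2C[C@H](C)[C@@H](O[Si](C)(C)C(C)(C)C)[C@H](C)[C@H]2[C@H](/C=C(C)/C=C(C)\I)C1(O[Si](C)(C)C)C#CCO[Si](C)(C)C(C)(C)C | intermediate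
29 | ethyl (E)-3-(4,4,5,5-tetramethyl-1,3,2-dioxaborolan-2-yl)prop-2-enoate | CCOC(=O)/C=C/B1OC(C)(C)C(C)(C)O1 | starting material
30 | ethyl (2E,4Z,6E)-4,6-dimethylhepta-2,4,6-trienoate on C1 (C2 OTMS and alkynyl, 7β-OTBS) | CC1=C[C@H]2C[C@H](C)[C@@H](O[Si](C)(C)C(C)(C)C)[C@H](C)[C@H]2[C@H](/C=C(C)/C=C(C)\C=C\C(=O)OCC)C1(O[Si](C)(C)C)C#CCO[Si](C)(C)C(C)(C)C | intermediate
31 | trienoic acid with free C2 carbinol (C2 OH and 3-(TBS-oxy)prop-1-ynyl, 7β-OTBS) | CC1=C[C@H]2C[C@H](C)[C@@H](O[Si](C)(C)C(C)(C)C)[C@H](C)[C@H]2[C@H](/C=C(C)/C=C(C)\C=C\C(=O)O)C1(O)C#CCO[Si](C)(C)C(C)(C)C | intermediate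
32 | bis-TBS ether of the target (7β-OTBS, C3′ OTBS, (E)-ylidene ketone, free acid) | CC1=C[C@H]2C[C@H](C)[C@@H](O[Si](C)(C)C(C)(C)C)[C@H](C)[C@H]2[C@H](/C=C(C)/C=C(C)\C=C\C(=O)O)/C1=C\C(=O)CO[Si](C)(C)C(C)(C)C | intermediate
33 | (2E,4Z,6E)-7-[(1R,2E,4aS,6S,7R,8R,8aR)-7-hydroxy-2-(3-hydroxy-2-oxopropylidene)-3,6,8-trimethyl-1,2,4a,5,6,7,8,8a-octahydronaphthalen-1-yl]-4,6-dimethylhepta-2,4,6-trienoic acid | CC1=C[C@H]2C[C@H](C)[C@@H](O)[C@H](C)[C@H]2[C@H](/C=C(C)/C=C(C)\C=C\C(=O)O)/C1=C\C(=O)CO | target

## Step count and least certain steps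

Total: 25 steps. Longest linear sequence: 24 steps (steps 1–9 and 11–25, from 1); step 10 is a one-step branch.

**Step 11 (key step).** The most likely failure is poor or reversed facial selectivity. The C7 silyloxy group is a 5-substituent of the enone and, through the chair-like approach trans to it, favours the α face, against the preference anti to the C8 methyl. Loss of the enol ether or epimerization at C4a on long contact with the Lewis acid is a second risk. Fallback: facial control is moved from the substrate to the reagent. 11 and 13 are combined under a chiral cationic oxazaborolidine Lewis acid (a B-aryl oxazaborolidine activated by Tf2NH), using the enantiomer that shields the α face of the coordinated enone, so that double stereodifferentiation delivers the β-face adduct. This sets out from 11 and 13 and comes back at 14; no new compound is made.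

**Step 24.** The carbinol is both allylic and propargylic, so ionization may lead to allylic transposition toward C4 or to elimination toward C1 instead of the 1,3-shift. The gold catalyst may also engage the polyene or the acid, and the ylidene may form as an E/Z mixture. Fallback, setting out from 31: ruthenium-catalysed trans-hydrosilylation ([Cp*Ru(MeCN)3]PF6, HSi(OEt)3), directed by the free tertiary hydroxyl, places silicon on C2′ and gives the vinylsilane F7. Tamao–Fleming oxidation (H2O2, KF, KHCO3) gives the β-hydroxy ketone F8. Acid-catalysed dehydration of the tertiary allylic alcohol (cat. TsOH) gives the conjugated ylidene ketone and comes back at 32.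

**Step 21.** Low Z-selectivity or low conversion of the α-iodo ylide with a conjugated, γ-enolizable aldehyde is possible. Fallback, setting out from 27: Still–Gennari olefination with methyl 2-[bis(2,2,2-trifluoroethoxy)phosphoryl]propanoate (KN(SiMe3)2, 18-crown-6) gives the (2Z,4E)-dienoate F4. iBu2AlH reduction gives the allylic alcohol F5, and MnO2 oxidation gives the (2Z)-dienal F6. Horner–Wadsworth–Emmons olefination with triethyl phosphonoacetate (LiCl, DBU) comes back at 30.

**Step 19.** The acidic chlorosulfonium reagent may strip the tertiary trimethylsilyl ether or ionize the doubly activated C2, or the TES ether may be cleaved incompletely. Fallback, setting out from 25: buffered HF·pyridine removes the triethylsilyl and trimethylsilyl groups and gives the diol F2, with the primary propargylic TBS ether retained. TEMPO/PhI(OAc)2 oxidizes only the primary hydroxyl to the β-hydroxy aldehyde F3. N-(trimethylsilyl)imidazole re-silylates the tertiary hydroxyl under neutral conditions and comes back at 26.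

**Step 16.** Competing γ-deprotonation at C4a, double hydroxymethylation, or dehydration of the aldol to the α-methylene ketone may occur, and the C1 face selectivity may be incomplete. Fallback, setting out from 18: the kinetic enolate is trapped with Me3SiCl as the cross-conjugated silyl dienol ether F1, which is purified and then hydroxymethylated by a Mukaiyama aldol reaction in water (aqueous formaldehyde, Yb(OTf)3, THF/H2O), coming back at 20.

## Further compounds

F0 | step 11 | none | none
F1 | step 16 | 2-(trimethylsilyloxy) 1,3-diene of 18 (C1=C2 silyl enol ether, C3=C4) | CC1=C[C@H]2C[C@H](C)[C@@H](O[Si](C)(C)C(C)(C)C)[C@H](C)[C@H]2C=C1O[Si](C)(C)C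
F2 | step 19 | diol: 1α-(hydroxymethyl), C2 OH and 3-(TBS-oxy)prop-1-ynyl | CC1=C[C@H]2C[C@H](C)[C@@H](O[Si](C)(C)C(C)(C)C)[C@H](C)[C@H]2[C@H](CO)C1(O)C#CCO[Si](C)(C)C(C)(C)C
F3 | step 19 | β-hydroxy aldehyde: 1α-formyl, C2 OH and 3-(TBS-oxy)prop-1-ynyl | CC1=C[C@H]2C[C@H](C)[C@@H](O[Si](C)(C)C(C)(C)C)[C@H](C)[C@H]2[C@H](C=O)C1(O)C#CCO[Si](C)(C)C(C)(C)C
F4 | step 21 | methyl (2Z,4E)-2,4-dimethylpenta-2,4-dienoate on C1 (C2 OTMS and alkynyl) | CC1=C[C@H]2C[C@H](C)[C@@H](O[Si](C)(C)C(C)(C)C)[C@H](C)[C@H]2[C@H](/C=C(C)/C=C(C)\C(=O)OC)C1(O[Si](C)(C)C)C#CCO[Si](C)(C)C(C)(C)C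
F5 | step 21 | (2Z,4E)-dienyl alcohol from F4 | CC1=C[C@H]2C[C@H](C)[C@@H](O[Si](C)(C)C(C)(C)C)[C@H](C)[C@H]2[C@H](/C=C(C)/C=C(C)\CO)C1(O[Si](C)(C)C)C#CCO[Si](C)(C)C(C)(C)C
F6 | step 21 | (2Z,4E)-dienal from F5 | CC1=C[C@H]2C[C@H](C)[C@@H](O[Si](C)(C)C(C)(C)C)[C@H](C)[C@H]2[C@H](/C=C(C)/C=C(C)\C=O)C1(O[Si](C)(C)C)C#CCO[Si](C)(C)C(C)(C)C
F7 | step 24 | (Z)-vinylsilane: C2 OH, C1′H=C2′[Si(OEt)3]–C3′H2OTBS, trienoic acid on C1 | CC1=C[C@H]2C[C@H](C)[C@@H](O[Si](C)(C)C(C)(C)C)[C@H](C)[C@H]2[C@H](/C=C(C)/C=C(C)\C=C\C(=O)O)C1(O)/C=C(/CO[Si](C)(C)C(C)(C)C)[Si](OCC)(OCC)OCC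
F8 | step 24 | β-hydroxy ketone: C2 OH, C1′H2–C2′(=O)–C3′H2OTBS, trienoic acid on C1 | CC1=C[C@H]2C[C@H](C)[C@@H](O[Si](C)(C)C(C)(C)C)[C@H](C)[C@H]2[C@H](/C=C(C)/C=C(C)\C=C\C(=O)O)C1(O)CC(=O)CO[Si](C)(C)C(C)(C)C
A1 | alternative 1 | aldehyde: ring B cyclohexene ketal with allyl on C4a and 1-oxopropan-2-yl on C8a | CC1=C[C@@H](CC=C)[C@@H]([C@@H](C)C=O)CC12OCCO2
A2 | alternative 1 | decalin carbinol with C2 ketal | CC1=C[C@H]2C[C@H](C)[C@@H](O)[C@H](C)[C@H]2CC13OCCO3
A3 | alternative 2 | ring A enone with (Z)-enone β-keto ester arm on C4a | COC(=O)CC(=O)/C(C)=C\[C@H]1C[C@H](C)C(=O)C(C)=C1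
A4 | alternative 2 | cis-fused ring B β-keto ester (enol form) with C7 ketone | CC1=C[C@H]2C[C@H](C)C(=O)[C@H](C)[C@H]2C(C(=O)OC)=C1O
A5 | alternative 3 | ring A cyclohexane with (Z)-enynone arm on C4a and silyl dienol ether arm on C8a | O=C(CO[Si](C)(C)C(C)(C)C)C#C/C(C)=C\[C@H]1C[C@H](C)[C@@H](O[Si](C)(C)C(C)(C)C)[C@H](C)[C@H]1C=CC(C)=CO[Si](C)(C)C(C)(C)C
A6 | alternative 3 | decalin with C1 enal arm and silylated hydroxyacetylidene | CC1=C[C@H]2C[C@H](C)[C@@H](O[Si](C)(C)C(C)(C)C)[C@H](C)[C@H]2[C@H](/C=C(C)/C=O)/C1=C\C(=O)CO[Si](C)(C)C(C)(C)C
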